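**Plan**
1. Retrosynthesis: cut C13–C16 (opens the five-membered ring C8–C15–C16–C13–C14), then C8–C15 (a 2-bromoallyl group). The C6 acid and C7 aldehyde are rejoined as the 6,7-diol of a temporary carbocyclic ring B. C9–C10 and C5–C6 are then cut back to a 2-oxocyclohexanecarboxylate (ring A) and an anisole (future ring C).
2. Forward: ring A with quaternary C4 is made first. The anisole is attached through C6–C7, and acid closes temporary ring B at C9–C10. Birch reductive alkylation dearomatises ring C and creates quaternary C8. Ring D is closed last. Periodate then opens ring B to the C7 aldehyde and, through a lactol held by the C19 acid, the C6 acid.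
3. Enabling feature: C13 is β to the C11 ketone and 1,3 to quaternary C8 across C14. The enone C11(=O)–C12=C13 with a 2-bromoallyl group on C8 therefore closes C13–C16 by 5-exo radical conjugate addition and leaves C16=C17 as the exocyclic methylene.
4. Stereochemistry: C4 from an auxiliary-controlled methylation; C5 and C10 from the trans-selective cyclisation relayed from C4; C8 by alkylation anti to the C10 methyl; C9 by equilibration under the constraint of ring B; C13 by the bridge geometry.
5. Locants follow kaurane/podocarpane numbering (C19 = carboxyl carbon on C4, C20 = methyl on C10).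

Key step: step 12

Assumption: the lithio-enamine methylation of step 2 is taken to give the (R)-ester with the L-valine auxiliary in toluene/HMPA; should the sense be opposite, the D-valine ester (or THF as solvent) is used and nothing else changes.

**Step 1**
Reactants: 1 tert-butyl 2-oxocyclohexane-1-carboxylate; 2 tert-butyl L-valinate
Product: 3 tert-butyl 2-{[(2S)-1-tert-butoxy-3-methyl-1-oxobutan-2-yl]amino}cyclohex-1-ene-1-carboxylate
Conditions: BF3·OEt2 (cat.), benzene, reflux, azeotropic removal of water
Reagents that add atoms: none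
Why: Acid-catalysed condensation of a β-keto ester with a primary amine should give the hydrogen-bonded enamino ester (vinylogous carbamate formation) without touching the valine stereocentre.

**Step 2**
Reactants: 3 tert-butyl 2-{[(2S)-1-tert-butoxy-3-methyl-1-oxobutan-2-yl]amino}cyclohex-1-ene-1-carboxylate
Product: 5 tert-butyl (1R)-1-methyl-2-oxocyclohexane-1-carboxylate, via methylated imine 4 (not isolated)
Conditions: LiN(iPr)2, toluene, HMPA (1 equiv), −78 °C; MeI; then 1 M HCl, 0 °C
Reagents that add atoms: iodomethane CI; water O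
Why: The chelated lithio-enamine should be C-methylated on the face left open by the auxiliary (auxiliary-controlled enamine alkylation, high enantioselectivity expected), and acid hydrolysis of the imine releases the quaternary β-keto ester and the recoverable amino ester.

**Step 3**
Reactants: 5 tert-butyl (1R)-1-methyl-2-oxocyclohexane-1-carboxylate
Product: 6 tert-butyl (1R)-1,3-dimethyl-2-oxocyclohexane-1-carboxylate (C3 epimer mixture)
Conditions: LiN(iPr)2, THF, −78 °C; MeI
Reagents that add atoms: iodomethane CI
Why: The ketone can enolise only towards C3 because C1 is quaternary, so lithium enolate C-methylation is regiospecific; the new centre (future C10) becomes a cation in step 6 and its configuration is of no consequence.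

**Step 4**
Reactants: 7 1-(2-bromoethyl)-3-methoxybenzene
Product: 8 2-(2-bromoethyl)-1-chloro-4-methoxybenzene
Conditions: N-chlorosuccinimide, MeCN, rt to 50 °C
Reagents that add atoms: N-chlorosuccinimide O=C1CCC(=O)N1Cl
Why: Electrophilic aromatic chlorination of a 3-alkylanisole should go para to the methoxy group, which blocks the position that would otherwise win in the ring closure of step 6.

**Step 5**
Reactants: 8 2-(2-bromoethyl)-1-chloro-4-methoxybenzene; 6 tert-butyl (1R)-1,3-dimethyl-2-oxocyclohexane-1-carboxylate
Product: 10 tert-butyl (1R)-2-[2-(2-chloro-5-methoxyphenyl)ethyl]-2-hydroxy-1,3-dimethylcyclohexane-1-carboxylate (C2/C3 epimer mixture), via Grignard reagent 9 (not isolated)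
Conditions: Mg, THF, rt; CeCl3, THF, −78 °C; then 6, −78 to 0 °C; aq. NH4Cl
Reagents that add atoms: none
Why: The organocerium reagent derived from the Grignard reagent should add to the hindered, enolisable ketone without deprotonation (organocerium 1,2-addition), the tert-butyl ester and aryl chloride being inert; all carbinol epimers converge in step 6.

**Step 6**
Reactants: 10 tert-butyl (1R)-2-[2-(2-chloro-5-methoxyphenyl)ethyl]-2-hydroxy-1,3-dimethylcyclohexane-1-carboxylate
Product: 12 ent-14-chloro-11-methoxypodocarpa-8,11,13-trien-19-oic acid [(1R,4aR,10aS)-8-chloro-5-methoxy-1,4a-dimethyl-1,2,3,4,4a,9,10,10a-octahydrophenanthrene-1-carboxylic acid], via unsaturated acid 11 (not isolated)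
Conditions: CF3CO2H, CH2Cl2, 0 °C; then MeSO3H, rt
Reagents that add atoms: none
Why: Acid cleaves the tert-butyl ester and ionises the tertiary alcohol, and the C10 cation reached through alkene 11 alkylates the only unsubstituted ortho carbon (intramolecular Friedel–Crafts cyclialkylation closing six-membered ring B); a chair-like closure with the chain equatorial and CO2H (not CH3) 1,3-diaxial to the new angular methyl should favour the trans-fused acid with C19 cis to C20.

**Step 7**
Reactants: 12 ent-14-chloro-11-methoxypodocarpa-8,11,13-trien-19-oic acid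
Product: 13 ent-11-methoxypodocarpa-8,11,13-trien-19-oic acid
Conditions: H2 (3 atm), Pd/C, NaOAc, MeOH, 40 °C
Reagents that add atoms: none
Why: Palladium-catalysed hydrogenolysis of the aryl chloride removes the blocking group, and no other reducible group is present.

**Step 8**
Reactants: 13 ent-11-methoxypodocarpa-8,11,13-trien-19-oic acid
Product: 14 ent-11-methoxy-7-oxopodocarpa-8,11,13-trien-19-oic acid
Conditions: CrO3, AcOH/H2O, rt
Reagents that add atoms: chromium trioxide O=[Cr](=O)=O
Why: Benzylic oxidation: C7 is the only benzylic methylene (C10 is quaternary), so the aryl ketone should form selectively.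

**Step 9**
Reactants: 14 ent-11-methoxy-7-oxopodocarpa-8,11,13-trien-19-oic acid; 15 2,3-dibromoprop-1-ene
Product: 17 ent-8-(2-bromoprop-2-en-1-yl)-11-methoxy-7-oxopodocarpa-9(11),13-dien-19-oic acid (bromoallyl group trans to the C10 methyl), via dilithium dienolate 16 (not isolated)
Conditions: Li (3.1 equiv), NH3(l)/THF, t-BuOH (1 equiv), −78 °C (blue colour discharged with a drop of isoprene); then 15, −78 °C; NH4Cl
Reagents that add atoms: none
Why: Birch reductive alkylation of an aryl ketone: two-electron reduction and protonation para to the acyl carbon (C12) give dienolate 16, which should be C-alkylated at C8 on the face opposite the axial C10 methyl, setting the quaternary centre and leaving the C9=C11 enol ether and the C13=C14 alkene.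

**Step 10**
Reactants: 17 ent-8-(2-bromoprop-2-en-1-yl)-11-methoxy-7-oxopodocarpa-9(11),13-dien-19-oic acid
Product: 18 ent-8-(2-bromoprop-2-en-1-yl)-6-hydroxy-11-methoxy-7-oxopodocarpa-9(11),13-dien-19-oic acid (6-OH trans to the C10 methyl)
Conditions: KN(SiMe3)2 (2.2 equiv), THF, −78 °C; 2-(phenylsulfonyl)-3-phenyloxaziridine; NH4Cl
Reagents that add atoms: 2-(phenylsulfonyl)-3-phenyloxaziridine O=S(=O)(N1OC1c1ccccc1)c1ccccc1
Why: The C7 ketone can enolise only towards C6 (C8 is quaternary), and the potassium enolate should be hydroxylated by the N-sulfonyloxaziridine (enolate oxidation) on the face away from C20, C19 and C14.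

**Step 11**
Reactants: 18 ent-8-(2-bromoprop-2-en-1-yl)-6-hydroxy-11-methoxy-7-oxopodocarpa-9(11),13-dien-19-oic acid
Product: 20 ent-8-(2-bromoprop-2-en-1-yl)-6,7-dihydroxy-11-oxopodocarp-12-en-19-oic acid (H9 trans to the C10 methyl; 6-OH trans and 7-OH cis to it), via diol enol ether 19 (not isolated)
Conditions: NaBH4, MeOH, 0 °C; then 2 M HCl, THF, rt
Reagents that add atoms: water O
Why: NaBH4 reduces the only ketone (axial hydride delivery, diequatorial diol expected) while C11 is still masked; aqueous acid then hydrolyses the enol ether, sets C9 by equilibration (ring C can only span the axial C8–C14 and equatorial C9–C11 bonds of the ring-B chair) and moves the C13=C14 bond into conjugation.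

**Step 12**
Reactants: 20 ent-8-(2-bromoprop-2-en-1-yl)-6,7-dihydroxy-11-oxopodocarp-12-en-19-oic acid
Product: 21 ent-6,7-dihydroxy-11-oxokaur-16-en-19-oic acid (6-OH trans and 7-OH cis to the C10 methyl)
Conditions: Bu3SnH (1.5 equiv, slow addition), AIBN (cat.), benzene, 80 °C
Reagents that add atoms: none
Why: Bu3Sn• abstracts bromine to give the σ-vinyl radical at C16, which adds to C13, the β-carbon of the enone C11(=O)–C12=C13, and the α-keto radical at C12 then takes hydrogen from Bu3SnH; the closest known reaction type is the tin hydride vinyl radical cyclisation onto an enone used for bicyclo[3.2.1]octanes. The ring C8–C15–C16–C13–C14 closes in the 5-exo-trig mode. The new stereocentre C13 is controlled by quaternary C8: the two-carbon tether can bridge C8 and C13 only on the face of ring C where C15 is axial, so H13 ends on the opposite face. The step needs 5-exo closure over 6-endo attack at C12 and cyclisation over direct reduction or hydrogen transfer; the polarity match (vinyl radical with enone β-carbon), the gauche C15/C13 relationship fixed by the ring-B-locked C8 and C9, and slow hydride addition should secure this. The exocyclic methylene is delivered directly because the radical centre is the internal alkene carbon.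

**Step 13**
Reactants: 21 ent-6,7-dihydroxy-11-oxokaur-16-en-19-oic acid
Product: 23 ent-6-hydroxy-7,11-dioxo-6,7-secokaur-16-en-19,6-olide (C6 lactol epimers), via open dialdehyde acid 22 (not isolated)
Conditions: NaIO4, THF/H2O, rt
Reagents that add atoms: none
Why: Periodate glycol cleavage opens temporary ring B without touching the alkene, and the C6 aldehyde should be trapped by the cis C19 acid as a five-membered hydroxylactone, which distinguishes it from the neopentyl C7 aldehyde.

**Step 14**
Reactants: 23 ent-6-hydroxy-7,11-dioxo-6,7-secokaur-16-en-19,6-olide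
Product: 25 ent-7,11-dioxo-6,7-secokaur-16-ene-6,19-dioic acid (target), via cyclic anhydride 24 (not isolated)
Conditions: TEMPO (cat.), PhI(OAc)2, CH2Cl2, rt; then NaHCO3, THF/H2O, 0 °C to rt; then 1 M HCl to pH 3, 0 °C
Reagents that add atoms: water O
Why: The oxoammonium oxidant should convert the lactol into the cyclic anhydride but leave the non-hydrated C7 aldehyde alone (lactol-to-lactone oxidation), and bicarbonate hydrolysis with cold acidification opens the anhydride to the diacid under conditions too mild to epimerise C9.

**Compound list**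
1 | tert-butyl 2-oxocyclohexane-1-carboxylate | O=C1CCCCC1C(=O)OC(C)(C)C | starting material
2 | tert-butyl L-valinate (S) | CC(C)[C@H](N)C(=O)OC(C)(C)C | starting material
3 | tert-butyl 2-{[(2S)-1-tert-butoxy-3-methyl-1-oxobutan-2-yl]amino}cyclohex-1-ene-1-carboxylate | CC(C)[C@H](NC1=C(C(=O)OC(C)(C)C)CCCC1)C(=O)OC(C)(C)C | intermediate
4 | tert-butyl (1R)-2-{[(2S)-1-tert-butoxy-3-methyl-1-oxobutan-2-yl]imino}-1-methylcyclohexane-1-carboxylate | CC(C)[C@H](N=C1CCCC[C@@]1(C)C(=O)OC(C)(C)C)C(=O)OC(C)(C)C | intermediate (not isolated)
5 | tert-butyl (1R)-1-methyl-2-oxocyclohexane-1-carboxylate | O=C1CCCC[C@@]1(C)C(=O)OC(C)(C)C | intermediate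
6 | tert-butyl (1R)-1,3-dimethyl-2-oxocyclohexane-1-carboxylate (C3 epimers) | CC1CCC[C@@](C)(C(=O)OC(C)(C)C)C1=O | intermediate
7 | 1-(2-bromoethyl)-3-methoxybenzene | COc1cccc(CCBr)c1 | starting material
8 | 2-(2-bromoethyl)-1-chloro-4-methoxybenzene | COc1ccc(Cl)c(CCBr)c1 | intermediate
9 | [2-(2-chloro-5-methoxyphenyl)ethyl]magnesium bromide | COc1ccc(Cl)c(CC[Mg]Br)c1 | intermediate (not isolated)
10 | tert-butyl (1R)-2-[2-(2-chloro-5-methoxyphenyl)ethyl]-2-hydroxy-1,3-dimethylcyclohexane-1-carboxylate (C2/C3 epimers) | COc1ccc(Cl)c(CCC2(O)C(C)CCC[C@@]2(C)C(=O)OC(C)(C)C)c1 | intermediate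
11 | (1R)-2-[2-(2-chloro-5-methoxyphenyl)ethyl]-1,3-dimethylcyclohex-2-ene-1-carboxylic acid | COc1ccc(Cl)c(CCC2=C(C)CCC[C@@]2(C)C(=O)O)c1 | intermediate (not isolated)
12 | ent-14-chloro-11-methoxypodocarpa-8,11,13-trien-19-oic acid; (1R,4aR,10aS)-8-chloro-5-methoxy-1,4a-dimethyl-1,2,3,4,4a,9,10,10a-octahydrophenanthrene-1-carboxylic acid | COc1ccc(Cl)c2c1[C@]1(C)CCC[C@@](C)(C(=O)O)[C@H]1CC2 | intermediate
13 | ent-11-methoxypodocarpa-8,11,13-trien-19-oic acid (1R,4aR,10aS) | COc1cccc2c1[C@]1(C)CCC[C@@](C)(C(=O)O)[C@H]1CC2 | intermediate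
14 | ent-11-methoxy-7-oxopodocarpa-8,11,13-trien-19-oic acid (1R,4aR,10aS) | COc1cccc2c1[C@]1(C)CCC[C@@](C)(C(=O)O)[C@H]1CC2=O | intermediate
15 | 2,3-dibromoprop-1-ene | C=C(Br)CBr | starting material
16 | dilithium salt of the C7 dienolate and C19 carboxylate (C7=C8, C9=C11, C13=C14) | [O-]C1=C2C=CCC(OC)=C2[C@]3(C)CCC[C@@](C)(C(=O)[O-])[C@H]3C1.[Li+].[Li+] | intermediate (not isolated)
17 | ent-8-(2-bromoprop-2-en-1-yl)-11-methoxy-7-oxopodocarpa-9(11),13-dien-19-oic acid (bromoallyl trans to the C10 methyl) | C=C(Br)C[C@]2(C3=O)C=CCC(OC)=C2[C@]1(C)CCC[C@@](C)(C(=O)O)[C@H]1C3 | intermediate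
18 | ent-8-(2-bromoprop-2-en-1-yl)-6-hydroxy-11-methoxy-7-oxopodocarpa-9(11),13-dien-19-oic acid (6-OH trans to the C10 methyl) | C=C(Br)C[C@]2(C3=O)C=CCC(OC)=C2[C@]1(C)CCC[C@@](C)(C(=O)O)[C@H]1[C@@H]3O | intermediate
19 | ent-8-(2-bromoprop-2-en-1-yl)-6,7-dihydroxy-11-methoxypodocarpa-9(11),13-dien-19-oic acid (7-OH cis to the C10 methyl) | C=C(Br)C[C@]2([C@@H]3O)C=CCC(OC)=C2[C@]1(C)CCC[C@@](C)(C(=O)O)[C@H]1[C@@H]3O | intermediate (not isolated)
20 | ent-8-(2-bromoprop-2-en-1-yl)-6,7-dihydroxy-11-oxopodocarp-12-en-19-oic acid (H9 trans to the C10 methyl) | C=C(Br)C[C@]2([C@@H]3O)CC=CC(=O)[C@H]2[C@]1(C)CCC[C@@](C)(C(=O)O)[C@H]1[C@@H]3O | intermediate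
21 | ent-6,7-dihydroxy-11-oxokaur-16-en-19-oic acid | C=C1C[C@]2([C@@H]3O)C[C@H]1CC(=O)[C@H]2[C@]1(C)CCC[C@@](C)(C(=O)O)[C@H]1[C@@H]3O | intermediate
22 | ent-6,7,11-trioxo-6,7-secokaur-16-en-19-oic acid (open dialdehyde acid) | C=C1C[C@]2(C=O)C[C@H]1CC(=O)[C@H]2[C@]1(C)CCC[C@@](C)(C(=O)O)[C@H]1C=O | intermediate (not isolated)
23 | ent-6-hydroxy-7,11-dioxo-6,7-secokaur-16-en-19,6-olide (lactol, C6 epimers) | C=C1C[C@]2(C=O)C[C@H]1CC(=O)[C@H]2[C@]1(C)CCC[C@@]3(C)C(=O)OC(O)[C@@H]13 | intermediate
24 | ent-7,11-dioxo-6,7-secokaur-16-ene-6,19-dioic anhydride | C=C1C[C@]2(C=O)C[C@H]1CC(=O)[C@H]2[C@]1(C)CCC[C@@]3(C)C(=O)OC(=O)[C@@H]13 | intermediate (not isolated)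
25 | ent-7,11-dioxo-6,7-secokaur-16-ene-6,19-dioic acid | C=C1C[C@]2(C=O)C[C@H]1CC(=O)[C@H]2[C@]1(C)CCC[C@@](C)(C(=O)O)[C@H]1C(=O)O | target

**Count and risks**
Total steps: 14. Longest linear sequence: 13 (steps 1–3 and 5–14; step 4 is a side branch).

Step 9. What may go wrong: over-reduction of the ketyl to the benzylic alcohol, protonation of the dienolate instead of alkylation, or alkylation on oxygen or on the wrong face. Fallback (sets out from 14, returns at 17): ring reduction and C–C bond formation are separated. Li/NH3/t-BuOH followed by NH4Cl should give the protonated dihydroaromatic keto acid ent-11-methoxy-7-oxopodocarpa-9(11),13-dien-19-oic acid F1. Its C8–H is α to the ketone and doubly allylic, so KN(SiMe3)2 (2.1 equiv, THF, −78 °C) should regenerate the dienolate under aprotic conditions, and alkylation with 15 gives 17.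

Step 6. What may go wrong: loss of stereocontrol at the ring fusion (cis fusion or the C4-epimeric relationship), closure of the C5 cation to a spiro-indane, or slow attack at the crowded carbon between the methoxy group and the chain. Fallback (sets out from 10, returns at 12): the carboxyl group is used as an internal directing group. CF3CO2H alone cleaves the ester, dehydrates and lactonises to the 19,10-lactone 8-[2-(2-chloro-5-methoxyphenyl)ethyl]-1,5-dimethyl-6-oxabicyclo[3.2.1]octan-7-one F2. AlCl3 (CH2Cl2/MeNO2) then ionises the tertiary C10–O bond, and the arene should attack C10 anti to the departing carboxylate (lactone Friedel–Crafts alkylation), placing C9 trans and the C10 methyl cis to C19 as in 12.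

Step 12. What may go wrong: reduction of the vinyl radical before cyclisation, intramolecular hydrogen transfer, or stannyl radical addition to the enone. Fallback (sets out from 20, returns at 21; it makes no new compound, F0): a palladium-catalysed reductive Heck cyclisation (Pd(OAc)2, PPh3, HCO2Na, DMF, 80 °C). Oxidative addition of zerovalent palladium into the C–Br bond, 5-exo carbopalladation of the enone at C13 and formate reduction of the palladium enolate should give 21 by a two-electron pathway with no free radical.

**Further compounds**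
F1 | step 9 | ent-11-methoxy-7-oxopodocarpa-9(11),13-dien-19-oic acid (C8–H, epimer mixture) | O=C3C2C=CCC(OC)=C2[C@]1(C)CCC[C@@](C)(C(=O)O)[C@H]1C3
F2 | step 6 | 8-[2-(2-chloro-5-methoxyphenyl)ethyl]-1,5-dimethyl-6-oxabicyclo[3.2.1]octan-7-one (19,10-lactone, chain syn to the lactone bridge) | COc1ccc(Cl)c(CC[C@@H]2[C@@]3(C)CCC[C@]2(C)OC3=O)c1
F0 | step 12 | none | none
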